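(The earlier runs and the new flask were computed on assumed constants, noise included.)

Plot the target in millimolar, not in percent of the charge, and your hunch that the percentage carries over to the new flask goes: at 8.00 h blue reads 16.4% and ochre 11.0%, yet these are 1.64 mM and 1.65 mM.

| setting | blue | ochre | flask |
|---|---|---|---|
| solid substrate | 10 mM | 15 mM | 20 mM |
| gas phase | 6.7 mM (held) | 6.7 mM (held) | 6.7 mM (held) |
| remark | run made earlier | run made earlier |  |
| time |  |  | 20 h |

| run | time / h | target / % |
|---|---|---|
| blue | 1.50 | 0 |
| blue | 2.50 | 1.1 |
| blue | 4.00 | 5.2 |
| blue | 6.00 | 9.4 |
| blue | 8.00 | 16.4 |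
| blue | 12.0 | 25.3 |
| blue | 20.0 | 27.4 |
| ochre | 1.00 | 0 |
| ochre | 3.00 | 1.8 |
| ochre | 6.00 | 6.6 |
| ochre | 8.00 | 11.0 |
| ochre | 12.0 | 18.2 |
| ochre | 15.0 | 23.0 |
| ochre | 20.0 | 28.2 |

(readings scatter by 1 percentage point)

- a species is counted by the solid substrate in it: one side product B counts as two
- given per volume of solution although it is solid: solid substrate
- at the start none of the gas is dissolved
- on the list of suspects stand: gas phase <-> dissolved gas; starting material + dissolved gas -> target; starting material -> side product A; starting material + target -> side product B; solid substrate <-> starting material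
- at the start none of the solid substrate is in solution

- how much target there is at 20 h, in percent of the solid substrate charged
- concentration of dissolved gas in solution at 20 h, in percent of saturation

I solve the early end first. From 6.00 h to 12.0 h blue gains target at 0.265 mM h⁻¹. This is the shared rate, the millimolar of target gained per hour on the straight stretch, apparent zero order in the charge, for ochre gives 0.257 mM h⁻¹ from 8.00 h to 15.0 h. Blue's line meets zero at 2.45 h.

At the late end, blue gains 2.1 percentage points from 12.0 h to 20.0 h and reads 27.4%, with ochre reading 28.2% at 20.0 h, so I take blue's reading, within the scatter, as a rough ceiling in percent of the charge. Joining the ends, the line puts the flask at 23.2% by 20 h, below that ceiling, so I commit to the line. The readings show target alone, so I give no number for the dissolved gas.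

The forecast says 22.5% of target and dissolved gas at 85% of saturation, on the suggestion that “solid dissolving keeps the starting material at a saturated level”.

The flask gives 25.2% of target, with dissolved gas at 83.7% of saturation.

    gas phase ⇌ dissolved gas, rate k1*(csat - [dissolved gas]) (kL = 0.269 h⁻¹)
    starting material + dissolved gas → target (k = 17.4 M⁻¹ h⁻¹)
    starting material → side product A (k = 0.205 h⁻¹)
    starting material + target → side product B (k = 1.77 M⁻¹ h⁻¹)
    solid substrate ⇌ starting material, rate k5*(cs5 - [starting material]) while solid is left; crystals form when [starting material] > cs5 (solubility = 13.0 mM, k = 0.114 h⁻¹)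

At 20 h the flask holds solid substrate at 0% and starting material at 8.96%. Between 8.0 h and 20 h the flask gains target at 0.295 mM h⁻¹, against the shared rate of 0.265 mM h⁻¹. For the same charge stopped at 8.0 h, the line gives 7.35%, and that flask holds 7.49%.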